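Ring B is closed last, across C6–C7 and C9–C10. The feature used is that C6 and C10 are the δ- and β-carbons of a 2-oxo ring A, so 4-methyleneisophorone is a 1,3-bis-electrophile. C7–C8–C9 of (R)-citronellic acid becomes the matching 1,3-bis-nucleophile once C7 carries an enantiopure sulfonimidoyl group. One lithium-mediated double conjugate addition joins the two ten-carbon halves, builds the quaternary C10 beside C9 and sets the cis ring fusion through the epimerisable C5. Sulfur removal, equilibrating reduction of the C2 ketone, angeloylation and ester cleavage finish the route.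

Key step: step 8

Remark on names: the bicyclic compounds are named on the labdane skeleton (C1–C10 in rings A and B, C11–C16 in the chain, C17 on C8, C18 and C19 on C4, C20 on C10) with explicit descriptors. The target is the cis-fused decalin with H-5, H-9 and CH3-20 on one face and the C2 oxygen and the C9 chain on the other.

Assumption: the induction by sulfur in step 8 rests on a chelate model; the two enantiomers of 4-methylbenzenesulfinamide 9 are equally available, and the route is written for the one that leads to 13.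

Step 1
Reactants: 1 2,6,6-trimethylcyclohex-2-ene-1,4-dione (ketoisophorone)
Product: 2 7,9,9-trimethyl-1,4-dioxaspiro[4.5]dec-6-en-8-one
Conditions: HOCH2CH2OH, 4-MeC6H4SO3H·H2O (cat.), benzene, reflux, Dean–Stark
Reagents that add atoms: ethane-1,2-diol, OCCO
Why: Acid-catalysed dioxolane formation should be selective for the C4 carbonyl, because the C1 carbonyl is flanked by the quaternary C6 and the methyl-bearing C2.

Step 2
Reactants: 2 7,9,9-trimethyl-1,4-dioxaspiro[4.5]dec-6-en-8-one
Product: 4 3,5,5-trimethyl-4-methylidenecyclohex-2-en-1-one, via β-hydroxysilane 3 (not isolated)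
Conditions: Me3SiCH2Li, THF, −78 to 0 °C; then 2 M HCl (aq), 25 °C
Reagents that add atoms: (trimethylsilyl)methyllithium, [Li]C[Si](C)(C)C; water, O
Why: 1,2-Addition of the silylmethyl carbanion to the non-enolisable hindered ketone, then acid-induced Peterson olefination with concurrent dioxolane hydrolysis, should give the cross-ring dienone, which the gem-dimethyl group keeps from aromatising.

Step 3
Reactants: 5 (3R)-3,7-dimethyloct-6-enoic acid ((R)-citronellic acid)
Product: 6 tert-butyl (3R)-3,7-dimethyloct-6-enoate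
Conditions: Me2NCH(Ot-Bu)2, toluene, 80 °C
Reagents that add atoms: N,N-dimethylformamide di-tert-butyl acetal, CN(C)C(OC(C)(C)C)OC(C)(C)C
Why: Neutral tert-butyl ester formation by alkyl transfer from the amide acetal leaves the acid-sensitive trisubstituted alkene and the C3 stereocentre (later C13) untouched.

Step 4
Reactants: 6 tert-butyl (3R)-3,7-dimethyloct-6-enoate
Product: 7 tert-butyl (3R,6E)-8-hydroxy-3,7-dimethyloct-6-enoate
Conditions: SeO2 (cat.), t-BuOOH, 2-hydroxybenzoic acid (cat.), CH2Cl2, 25 °C
Reagents that add atoms: tert-butyl hydroperoxide, CC(C)(C)OO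
Why: Riley allylic oxidation (ene reaction, then 2,3-sigmatropic shift) is selective for the (E)-methyl group of a trisubstituted alkene and should give the (E)-allylic alcohol.

Step 5
Reactants: 7 tert-butyl (3R,6E)-8-hydroxy-3,7-dimethyloct-6-enoate
Product: 8 tert-butyl (3R,6E)-8-bromo-3,7-dimethyloct-6-enoate
Conditions: CBr4, PPh3, CH2Cl2, 0 °C
Reagents that add atoms: tetrabromomethane, BrC(Br)(Br)Br
Why: The Appel reaction replaces the primary allylic hydroxyl by bromide through SN2 attack on the oxyphosphonium ion, without allylic transposition at 0 °C.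

Step 6
Reactants: 9 4-methylbenzenesulfinamide (enantiomer giving the (5R,9S,10S) ring system in step 8)
Product: 10 N-(2,2-dimethylpropanoyl)-4-methylbenzenesulfinamide
Conditions: NaH (2.2 equiv), THF, 0 °C; t-BuCOCl; then 1 M HCl (aq)
Reagents that add atoms: 2,2-dimethylpropanoyl chloride, CC(C)(C)C(=O)Cl
Why: N-Acylation of the sulfinamide anion occurs at nitrogen and does not touch the sulfur stereocentre.

Step 7
Reactants: 10 N-(2,2-dimethylpropanoyl)-4-methylbenzenesulfinamide, 8 tert-butyl (3R,6E)-8-bromo-3,7-dimethyloct-6-enoate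
Product: 11 tert-butyl (3R,6E)-8-[N-(2,2-dimethylpropanoyl)-S-(4-methylphenyl)sulfonimidoyl]-3,7-dimethyloct-6-enoate
Conditions: NaH, 15-crown-5, 1,4-dioxane, 25 °C
Reagents that add atoms: none
Why: S-Selective alkylation of the N-acyl sulfinamide anion at the sulfur lone pair (SN2 at the primary allylic bromide) should give the sulfoximine with retention at sulfur and unchanged (E) geometry.

Step 8
Reactants: 11 tert-butyl (3R,6E)-8-[N-(2,2-dimethylpropanoyl)-S-(4-methylphenyl)sulfonimidoyl]-3,7-dimethyloct-6-enoate, 4 3,5,5-trimethyl-4-methylidenecyclohex-2-en-1-one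
Product: 13 tert-butyl (5R,9S,10S,13R)-7-[N-(2,2-dimethylpropanoyl)-S-(4-methylphenyl)sulfonimidoyl]-2-oxo-5,10-cis-labd-7-en-15-oate, via open-chain 1,6-adduct 12 (not isolated)
Conditions: LiN(SiMe3)2 (1.05 equiv), THF, −78 °C; add 4; −78 to 0 °C; NH4Cl (aq)
Reagents that add atoms: none
Why: Proposed new method: the lithiated sulfoximine adds through its α-carbon C7 to the exposed δ-methylene C6 of the dienone (carbonyl 1,2-adducts revert on warming), the dienolate is protonated at C5 by the more acidic C7–H, and the regenerated sulfonimidoyl-allyl anion attacks the enone β-carbon C10 through its γ-carbon C9, so that a double conjugate addition forms C6–C7 and C9–C10 as a formal [3+3] annulation. The closest known reaction types are the conjugate additions of lithiated allylic sulfones and sulfoximines to cyclic enones through the α- or the γ-terminus and the intramolecular Michael addition that gives cis-fused decalones; their union in one flask, ending on a β,β-disubstituted enone, is the new element. Ring B closes in the 6-exo-trig mode, the only one open to the tethered anion, since α-attack would give a cyclobutane. C5 epimerises through the dienolate and is fixed only on ring closure, which requires C6 and C9 on the same face of ring A and so gives the cis fusion (H-5 syn to CH3-20); C9 and C10 follow from a lithium-bridged closed transition state (sulfonimidoyl oxygen–Li–enone oxygen) that holds ring A over the allyl unit with the C11 chain in the outer position, which puts H-9 syn to CH3-20. The absolute sense at C5, C9 and C10, which the remote C13 cannot control, is assigned to the sulfur stereocentre inside that chelate, and any ring-antipodal product would be a diastereomer at a neighbouring centre and hence separable. The step needs α- before γ-reactivity and 1,6- before 1,4-addition, which the sulfone-like charge at C7 and the hindered C10, reached only intramolecularly, should secure.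

Step 9
Reactants: 13 tert-butyl (5R,9S,10S,13R)-7-[N-(2,2-dimethylpropanoyl)-S-(4-methylphenyl)sulfonimidoyl]-2-oxo-5,10-cis-labd-7-en-15-oate
Product: 14 tert-butyl (5R,9R,10S,13R)-2-oxo-5,10-cis-labd-7-en-15-oate
Conditions: 6% Na(Hg), Na2HPO4, MeOH–THF, −20 °C
Reagents that add atoms: none
Why: Electron-transfer cleavage of the vinylic C–S bond, as in the desulfonylation of vinyl sulfones, should replace sulfur by hydrogen at C7 without moving the C7=C8 bond, and it returns sulfinamide 10.

Step 10
Reactants: 14 tert-butyl (5R,9R,10S,13R)-2-oxo-5,10-cis-labd-7-en-15-oate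
Product: 15 tert-butyl (2S,5R,9R,10S,13R)-2-hydroxy-5,10-cis-labd-7-en-15-oate
Conditions: Al(Oi-Pr)3 (0.3 equiv), i-PrOH, acetone (5 mol%), 82 °C
Reagents that add atoms: none
Why: Meerwein–Ponndorf–Verley reduction under equilibrating (Oppenauer-coupled) conditions should give the thermodynamic equatorial alcohol with oxygen anti to CH3-20, because the axial epimer would be syn-diaxial to both CH3-20 and the axial C4 methyl group.

Step 11
Reactants: 15 tert-butyl (2S,5R,9R,10S,13R)-2-hydroxy-5,10-cis-labd-7-en-15-oate, 16 (2Z)-2-methylbut-2-enoic acid (angelic acid)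
Product: 18 tert-butyl (2S,5R,9R,10S,13R)-2-[(2Z)-2-methylbut-2-enoyloxy]-5,10-cis-labd-7-en-15-oate, via mixed anhydride 17 (not isolated)
Conditions: 16, 2,4,6-Cl3C6H2COCl, Et3N, toluene, 25 °C; then 15, toluene, 80 °C
Reagents that add atoms: none
Why: Yamaguchi esterification run without a nucleophilic catalyst should transfer the angeloyl group to the unhindered equatorial alcohol with retention at C2 and without Z-to-E isomerisation to the tiglate.

Step 12
Reactants: 18 tert-butyl (2S,5R,9R,10S,13R)-2-[(2Z)-2-methylbut-2-enoyloxy]-5,10-cis-labd-7-en-15-oate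
Product: 19 (2S,5R,9R,10S,13R)-2-[(2Z)-2-methylbut-2-enoyloxy]-5,10-cis-labd-7-en-15-oic acid (CNP0248298.1)
Conditions: CF3CO2H, CH2Cl2, 0 °C
Reagents that add atoms: none
Why: Acidolysis of the tert-butyl ester (E1 loss of 2-methylpropene) should free the C15 acid at 0 °C without touching the angelate or the trisubstituted alkene.

Compound list
1 | 2,6,6-trimethylcyclohex-2-ene-1,4-dione (ketoisophorone) | CC1=CC(=O)CC(C)(C)C1=O | starting material
2 | 7,9,9-trimethyl-1,4-dioxaspiro[4.5]dec-6-en-8-one | CC1=CC2(OCCO2)CC(C)(C)C1=O | intermediate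
3 | 7,9,9-trimethyl-8-[(trimethylsilyl)methyl]-1,4-dioxaspiro[4.5]dec-6-en-8-ol (racemic β-hydroxysilane, not isolated) | CC1=CC2(OCCO2)CC(C)(C)C1(O)C[Si](C)(C)C | intermediate
4 | 3,5,5-trimethyl-4-methylidenecyclohex-2-en-1-one (4-methyleneisophorone) | CC1=CC(=O)CC(C)(C)C1=C | intermediate
5 | (3R)-3,7-dimethyloct-6-enoic acid ((R)-citronellic acid) | CC(C)=CCC[C@@H](C)CC(=O)O | starting material
6 | tert-butyl (3R)-3,7-dimethyloct-6-enoate | CC(C)=CCC[C@@H](C)CC(=O)OC(C)(C)C | intermediate
7 | tert-butyl (3R,6E)-8-hydroxy-3,7-dimethyloct-6-enoate | OC/C(C)=C/CC[C@@H](C)CC(=O)OC(C)(C)C | intermediate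
8 | tert-butyl (3R,6E)-8-bromo-3,7-dimethyloct-6-enoate | BrC/C(C)=C/CC[C@@H](C)CC(=O)OC(C)(C)C | intermediate
9 | 4-methylbenzenesulfinamide (one enantiomer; hand at sulfur not drawn here or in 10–13 and F4) | Cc1ccc(cc1)S(=O)N | starting material
10 | N-(2,2-dimethylpropanoyl)-4-methylbenzenesulfinamide | Cc1ccc(cc1)S(=O)NC(=O)C(C)(C)C | intermediate
11 | tert-butyl (3R,6E)-8-[N-(2,2-dimethylpropanoyl)-S-(4-methylphenyl)sulfonimidoyl]-3,7-dimethyloct-6-enoate | Cc1ccc(cc1)S(=O)(=NC(=O)C(C)(C)C)C/C(C)=C/CC[C@@H](C)CC(=O)OC(C)(C)C | intermediate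
12 | tert-butyl (3R,6E)-8-[N-(2,2-dimethylpropanoyl)-S-(4-methylphenyl)sulfonimidoyl]-3,7-dimethyl-9-(2,6,6-trimethyl-4-oxocyclohex-2-en-1-yl)non-6-enoate (open-chain 1,6-adduct, both epimers at C8 and at the ring carbon, not isolated) | CC1=CC(=O)CC(C)(C)C1CC(/C(C)=C/CC[C@@H](C)CC(=O)OC(C)(C)C)S(=O)(=NC(=O)C(C)(C)C)c1ccc(C)cc1 | intermediate
13 | tert-butyl (5R,9S,10S,13R)-7-[N-(2,2-dimethylpropanoyl)-S-(4-methylphenyl)sulfonimidoyl]-2-oxo-5,10-cis-labd-7-en-15-oate (H-5, H-9 and CH3-20 on one face; sulfur unchanged in space from 11) | O=C1CC(C)(C)[C@H]2CC(S(=O)(=NC(=O)C(C)(C)C)c3ccc(C)cc3)=C(C)[C@@H](CC[C@@H](C)CC(=O)OC(C)(C)C)[C@@]2(C)C1 | intermediate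
14 | tert-butyl (5R,9R,10S,13R)-2-oxo-5,10-cis-labd-7-en-15-oate | O=C1CC(C)(C)[C@H]2CC=C(C)[C@@H](CC[C@@H](C)CC(=O)OC(C)(C)C)[C@@]2(C)C1 | intermediate
15 | tert-butyl (2S,5R,9R,10S,13R)-2-hydroxy-5,10-cis-labd-7-en-15-oate | O[C@H]1CC(C)(C)[C@H]2CC=C(C)[C@@H](CC[C@@H](C)CC(=O)OC(C)(C)C)[C@@]2(C)C1 | intermediate
16 | (2Z)-2-methylbut-2-enoic acid (angelic acid) | C/C=C(/C)C(=O)O | starting material
17 | (2Z)-2-methylbut-2-enoic 2,4,6-trichlorobenzoic anhydride (not isolated) | C/C=C(/C)C(=O)OC(=O)c1c(Cl)cc(Cl)cc1Cl | intermediate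
18 | tert-butyl (2S,5R,9R,10S,13R)-2-[(2Z)-2-methylbut-2-enoyloxy]-5,10-cis-labd-7-en-15-oate | C/C=C(/C)C(=O)O[C@H]1CC(C)(C)[C@H]2CC=C(C)[C@@H](CC[C@@H](C)CC(=O)OC(C)(C)C)[C@@]2(C)C1 | intermediate
19 | (2S,5R,9R,10S,13R)-2-[(2Z)-2-methylbut-2-enoyloxy]-5,10-cis-labd-7-en-15-oic acid (CNP0248298.1) | C/C=C(/C)C(=O)O[C@H]1CC(C)(C)[C@H]2CC=C(C)[C@@H](CC[C@@H](C)CC(=O)O)[C@@]2(C)C1 | target

Total step count: 12. Longest linear sequence: 9 steps (5 → 6 → 7 → 8 → 11 → 13 → 14 → 15 → 18 → 19; steps 3, 4, 5, 7, 8, 9, 10, 11, 12).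

Steps most likely to fail

Step 8. The allyl anion may react through its γ-carbon or add 1,2 or 1,4 in the first bond formation; ring closure at the hindered C10 may not occur; and facial control by sulfur may be poor. The fallback gives up the one-flask, sulfur-controlled annulation for a stepwise sequence with an achiral sulfone. It sets out from bromide 8 and dienone 4. Displacement of 8 with PhSO2Na in DMF should give tert-butyl (3R,6E)-8-(benzenesulfonyl)-3,7-dimethyloct-6-enoate F1. Its lithium salt (LiN(SiMe3)2, THF, −78 to −20 °C, acetic acid quench) should add through the α-carbon to the δ-methylene of 4 to give the isolated open-chain keto sulfone F2. t-BuOLi in THF at 0 °C should then close ring B by intramolecular Michael addition to the bicyclic vinyl sulfone F3, which is freed from its ring-antipodal diastereomer by preparative chromatography on a chiral stationary phase. Na(Hg)/Na2HPO4 in MeOH removes the sulfonyl group, and the route is rejoined at ketone 14.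

Step 9. The C2 ketone may be over-reduced or enter ketyl side reactions, and the C7=C8 bond may migrate through an allyl anion under electron-transfer conditions. The fallback cleaves the C–S bond by nickel-catalysed hydrogenolysis after masking the ketone. It sets out from 13. Me3SiOCH2CH2OSiMe3 with catalytic Me3SiOSO2CF3 in CH2Cl2 at −78 °C should give the 2,2-ethylenedioxy derivative F4. i-PrMgCl with catalytic Ni(acac)2 in THF at 0 °C should replace the sulfonimidoyl group by hydrogen (cross-coupling with β-hydride transfer, as known for vinyl sulfones) to give the dioxolane F5. Aqueous acetic acid in THF frees the ketone, and the route is rejoined at 14.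

Step 11. The angeloyl group may isomerise to the tigloyl group during acid activation, or acyl transfer may stall. The fallback makes the ester by O-alkylation of the angelate anion, which needs no activation of the acid. It sets out from ketone 14. LiBH(s-Bu)3 in THF at −78 °C should attack anti to the two syn-axial methyl groups and give the axial alcohol tert-butyl (2R,5R,9R,10S,13R)-2-hydroxy-5,10-cis-labd-7-en-15-oate F6. MeSO2Cl/Et3N should give the mesylate F7. Caesium angelate, made from 16 and Cs2CO3, should displace it with inversion in DMF at 60 °C (SN2), and the route is rejoined at 18, bypassing 15.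

Further compounds
F1 | step 8 | tert-butyl (3R,6E)-8-(benzenesulfonyl)-3,7-dimethyloct-6-enoate | O=S(=O)(C/C(C)=C/CC[C@@H](C)CC(=O)OC(C)(C)C)c1ccccc1
F2 | step 8 | tert-butyl (3R,6E)-8-(benzenesulfonyl)-3,7-dimethyl-9-(2,6,6-trimethyl-4-oxocyclohex-2-en-1-yl)non-6-enoate (epimers at C8 and at the ring carbon) | CC1=CC(=O)CC(C)(C)C1CC(/C(C)=C/CC[C@@H](C)CC(=O)OC(C)(C)C)S(=O)(=O)c1ccccc1
F3 | step 8 | tert-butyl (5R,9S,10S,13R)-7-(benzenesulfonyl)-2-oxo-5,10-cis-labd-7-en-15-oate | O=C1CC(C)(C)[C@H]2CC(S(=O)(=O)c3ccccc3)=C(C)[C@@H](CC[C@@H](C)CC(=O)OC(C)(C)C)[C@@]2(C)C1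
F4 | step 9 | tert-butyl (5R,9S,10S,13R)-7-[N-(2,2-dimethylpropanoyl)-S-(4-methylphenyl)sulfonimidoyl]-2,2-(ethane-1,2-diyldioxy)-5,10-cis-labd-7-en-15-oate | O1CCOC12CC(C)(C)[C@H]3CC(S(=O)(=NC(=O)C(C)(C)C)c4ccc(C)cc4)=C(C)[C@@H](CC[C@@H](C)CC(=O)OC(C)(C)C)[C@@]3(C)C2
F5 | step 9 | tert-butyl (5R,9R,10S,13R)-2,2-(ethane-1,2-diyldioxy)-5,10-cis-labd-7-en-15-oate | O1CCOC12CC(C)(C)[C@H]3CC=C(C)[C@@H](CC[C@@H](C)CC(=O)OC(C)(C)C)[C@@]3(C)C2
F6 | step 11 | tert-butyl (2R,5R,9R,10S,13R)-2-hydroxy-5,10-cis-labd-7-en-15-oate | O[C@@H]1CC(C)(C)[C@H]2CC=C(C)[C@@H](CC[C@@H](C)CC(=O)OC(C)(C)C)[C@@]2(C)C1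
F7 | step 11 | tert-butyl (2R,5R,9R,10S,13R)-2-(methanesulfonyloxy)-5,10-cis-labd-7-en-15-oate | CS(=O)(=O)O[C@@H]1CC(C)(C)[C@H]2CC=C(C)[C@@H](CC[C@@H](C)CC(=O)OC(C)(C)C)[C@@]2(C)C1
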